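Target is what I can count, but c counts whatever has left electrophile, dormant form included, so I want a bridge from target to c. This flask is followed so far as below.

in all of them: electrophile 0.20 M
- south: nucleophile 2 equiv (fed, over 80 s); free base 2 equiv; the very flask that is asked about, followed so far; the fed solution adds 0.25 times the starting volume
- flask: nucleophile 2.00 equiv (fed, over 80 s); free base 2.00 equiv; the fed solution adds 0.25 times the starting volume; time 12 min

south run (percent of the electrophile charged)

| time / min | electrophile / % | target / % |
|---|---|---|
| 0.500 | 71.2 | 5.3 |
| 1.00 | 52.1 | 17.5 |
| 1.50 | 39.9 | 31.0 |
| 2.00 | 34.0 | 41.7 |
| 2.50 | 27.6 | 48.7 |
| 3.00 | 23.9 | 53.2 |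
| 4.00 | 21.1 | 63.3 |

(standard deviation of a reading: 1 percentage point)

- charges are per starting volume, the dose included; the dosed solution carries all of it
- steps that have been proposed: electrophile + nucleophile <-> acid set free + target; nucleophile + acid set free <-> protonated nucleophile; acid set free + free base <-> salt of the base; electrophile <-> dormant form
- what has gone from electrophile into another species counts as reacted, even if it can come back
- the earlier runs do not show how much of nucleophile is bound; that part of a forecast is a guess

- part of the electrophile that has reacted at 12 min
- share of the unused nucleophile that is free and not bound as protonated nucleophile, at 12 min

I call u the part of the charged electrophile that is not yet target, and I build the flask one process at a time, comparing rates at one moment, near 3.00 min, after the feed. First comes the main step by itself. The rise of target over the last readings, divided by the mean electrophile there, gives as a reading a pseudo-first-order constant k = 0.405 /min. From the reading u = 46.8%, this first reckoning gives 1.22% at 12 min.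

Second comes the dormant form. Electrophile and target fall short of the charge, so I define the open share s, the part of u standing as electrophile, read over the last readings as 55.2%. So u decays at s·k = 0.224 /min, slower than k.

Third, the comparison drifts. Unused nucleophile per electrophile charged is 1 + u before any binding, and this falls from 147% as u shrinks. Integrating that gives u = 8.80%, so c = 1 − s·u = 95.1%. Nucleophile bound by the acid is not in this reckoning, and for that share, hence fr, I have no reading.

The forecast gives c = 94.5% (90% to 97.5%), below mine, and fr = 68% (40% to 97%), which it calls a guess. On electrophile its words are: “about 55% of the unconverted pool stays as electrophile”.

The flask gives c = 94.7% and fr = 64.7%.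

    electrophile + nucleophile ⇌ acid set free + target (K = 6.10, k = 0.0390 /M/s)
    nucleophile + acid set free ⇌ protonated nucleophile, settled at all times (K = 3300 /M)
    acid set free + free base ⇌ salt of the base, settled at all times (K = 2100 /M)
    electrophile ⇌ dormant form (K = 0.680, k = 0.0110 /s)

At 12.0 min this flask holds 90.4% target, and the open share as read turns the remainder into 5.30% electrophile, against 5.31% in the flask. The neighbouring flask, with 3.40 equiv of free base, reaches 91.7% target, so the same share gives 4.58% electrophile, against 4.5% there, and its c stands at 95.5%.

The data are simulated for substances that don't exist, noise included.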